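**Retrosynthetic overview**
- Target ⇒ fluoride desilylation of its bis-TBS ether (side-chain OH and 4-hydroxyphenyl OH protected, guaiacyl OH free).
- Tetrahydropyran-4-one ring, the aryl–C2 bond and the two ring stereocentres ⇒ one-pot four-to-six ring expansion of 3-ethoxycyclobutanone with an (S)-α-silyloxy aldehyde, then Friedel–Crafts capture of the resulting oxocarbenium by guaiacol.
- (S)-α-Silyloxy aldehyde ⇒ methyl (S)-glycidate (source of the carbinol stereocentre) + 4-silyloxyphenyl Grignard (copper-catalysed epoxide opening), silylation, partial reduction.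
- Guaiacol ⇒ catechol + MeI.
- Ring order: both benzene rings are bought; the only ring built is the tetrahydropyranone, made from the four-membered ring in the penultimate step.

Assumption: the silylated bromophenol, the glycidate (≥98% ee) and the ethoxycyclobutanone are bought as catalogue items. TBS = tert-butyldimethylsilyl, TBSO = its ether.

**Step 1**
Reactants: 1 catechol (benzene-1,2-diol)
Product: 2 guaiacol (2-methoxyphenol)
Conditions: MeI (1.0 equiv), K2CO3 (1.0 equiv), acetone, 56 °C; distillation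
Reagents that add atoms: iodomethane (MeI), CI
Why: Williamson ether synthesis with one equivalent of base and MeI methylates one of the two equivalent phenols, and catechol and veratrole are removed by distillation; no stereocentre.

**Step 2**
Reactants: 3 (4-bromophenoxy)(tert-butyl)dimethylsilane; 4 methyl (2S)-oxirane-2-carboxylate (methyl (S)-glycidate)
Product: 6 methyl (2S)-3-[4-(TBSO)phenyl]-2-hydroxypropanoate, via arylmagnesium bromide 5 (not isolated)
Conditions: 3, Mg, THF, 50 °C; then CuI (10 mol%), 4, THF, −40 → −20 °C; then H2O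
Reagents that add atoms: none
Why: Copper-catalysed Grignard epoxide opening (SN2 at the unsubstituted C3 of the glycidic ester, faster at −40 °C than addition to the ester) forms the benzylic CH2 and leaves C2 untouched, so the (S) carbinol comes from the chiral pool.

**Step 3**
Reactants: 6 methyl (2S)-3-[4-(TBSO)phenyl]-2-hydroxypropanoate
Product: 7 methyl (2S)-2-(TBSO)-3-[4-(TBSO)phenyl]propanoate
Conditions: TBSCl, imidazole, DMF, 23 °C
Reagents that add atoms: tert-butyldimethylsilyl chloride (TBSCl), CC(C)(C)[Si](C)(C)Cl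
Why: Standard silyl ether formation masks the secondary alcohol and supplies the bulky, non-chelating α-substituent needed for Felkin–Anh control in step 5; the stereocentre is not touched.

**Step 4**
Reactants: 7 methyl (2S)-2-(TBSO)-3-[4-(TBSO)phenyl]propanoate
Product: 8 (2S)-2-(TBSO)-3-[4-(TBSO)phenyl]propanal
Conditions: i-Bu2AlH (1.1 equiv), CH2Cl2, −78 °C; then aq. potassium sodium tartrate (KNaC4H4O6)
Reagents that add atoms: none
Why: Partial ester reduction with i-Bu2AlH works because the aluminium hemiacetal is stable at −78 °C and gives the aldehyde only on work-up, and the α-silyloxy centre does not epimerise under cold, non-basic conditions.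

**Step 5**
Reactants: 8 (2S)-2-(TBSO)-3-[4-(TBSO)phenyl]propanal; 9 3-ethoxycyclobutan-1-one; 2 guaiacol
Product: 13 (2S,6R)-6-[(1S)-1-(TBSO)-2-[4-(TBSO)phenyl]ethyl]-2-(4-hydroxy-3-methoxyphenyl)tetrahydro-4H-pyran-4-one, via ethoxy acetal 10 (not isolated), via dihydropyranone 11 (not isolated), via 2,6-trans epimer 12 (not isolated)
Conditions: 9 (1.3 equiv), BF3·OEt2 (30 mol%), CH2Cl2, −45 °C, 2 h; then 2 (1.3 equiv), (CF3)2CHOH, −45 → 0 °C
Reagents that add atoms: none
Why: Proposed new method: BF3 opens the donor–acceptor cyclobutanone 9 at C2–C3 to a 1,4-zwitterion (boron enolate plus ethoxycarbenium) whose enolate adds to 8 in the Felkin–Anh (1,2-anti) sense, setting ring C6 as R, and whose carbenium is closed by the new alkoxide to acetal 10 (four-to-six ring expansion); loss of EtOH gives 11, whose acid-activated oxocarbenium is attacked by the carbon para to the free OH of guaiacol (stronger donor than OMe, ortho sites hindered) in a Friedel–Crafts reaction, and the kinetic axial adduct 12 equilibrates by reversible benzylic C–O ionisation and oxa-Michael reclosure on the aryl side only to the diequatorial 2,6-cis ketone 13 (aryl carbon S); the closest known reactions are the BF3-promoted formal [4+2] ring expansion of 3-alkoxycyclobutanones with aldehydes and the Friedel–Crafts C-arylation of glycosyl oxocarbenium ions by phenols, which have not been combined or run with a chiral α-silyloxy aldehyde.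

**Step 6**
Reactants: 13 (2S,6R)-6-[(1S)-1-(TBSO)-2-[4-(TBSO)phenyl]ethyl]-2-(4-hydroxy-3-methoxyphenyl)tetrahydro-4H-pyran-4-one
Product: 14 (2S,6R)-2-(4-hydroxy-3-methoxyphenyl)-6-[(1S)-1-hydroxy-2-(4-hydroxyphenyl)ethyl]tetrahydro-4H-pyran-4-one (CNP0222055.1)
Conditions: HF·pyridine, THF/pyridine, 0 → 23 °C
Reagents that add atoms: none
Why: Fluoride desilylation (Si–F bond formation) frees the phenol and the secondary alcohol under buffered, mildly acidic conditions that do not open the β-alkoxy ketone, so all three stereocentres are retained.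

**Compound list**
1 | catechol (benzene-1,2-diol) | Oc1ccccc1O | starting material
2 | guaiacol (2-methoxyphenol) | COc1ccccc1O | intermediate
3 | (4-bromophenoxy)(tert-butyl)dimethylsilane (TBS-protected 4-bromophenol) | CC(C)(C)[Si](C)(C)Oc1ccc(Br)cc1 | starting material
4 | methyl (2S)-oxirane-2-carboxylate (methyl (S)-glycidate) | COC(=O)[C@@H]1CO1 | starting material
5 | [4-(TBSO)phenyl]magnesium bromide | CC(C)(C)[Si](C)(C)Oc1ccc([Mg]Br)cc1 | intermediate (not isolated)
6 | methyl (2S)-3-[4-(TBSO)phenyl]-2-hydroxypropanoate | COC(=O)[C@@H](O)Cc1ccc(O[Si](C)(C)C(C)(C)C)cc1 | intermediate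
7 | methyl (2S)-2-(TBSO)-3-[4-(TBSO)phenyl]propanoate | COC(=O)[C@@H](O[Si](C)(C)C(C)(C)C)Cc1ccc(O[Si](C)(C)C(C)(C)C)cc1 | intermediate
8 | (2S)-2-(TBSO)-3-[4-(TBSO)phenyl]propanal | O=C[C@@H](O[Si](C)(C)C(C)(C)C)Cc1ccc(O[Si](C)(C)C(C)(C)C)cc1 | intermediate
9 | 3-ethoxycyclobutan-1-one | CCOC1CC(=O)C1 | starting material
10 | (6R)-6-[(1S)-1-(TBSO)-2-[4-(TBSO)phenyl]ethyl]-2-ethoxytetrahydro-4H-pyran-4-one (both C2 epimers) | CCOC1CC(=O)C[C@H]([C@@H](O[Si](C)(C)C(C)(C)C)Cc2ccc(O[Si](C)(C)C(C)(C)C)cc2)O1 | intermediate (not isolated)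
11 | (2R)-2-[(1S)-1-(TBSO)-2-[4-(TBSO)phenyl]ethyl]-2,3-dihydro-4H-pyran-4-one | O=C1C[C@H]([C@@H](O[Si](C)(C)C(C)(C)C)Cc2ccc(O[Si](C)(C)C(C)(C)C)cc2)OC=C1 | intermediate (not isolated)
12 | (2R,6R)-6-[(1S)-1-(TBSO)-2-[4-(TBSO)phenyl]ethyl]-2-(4-hydroxy-3-methoxyphenyl)tetrahydro-4H-pyran-4-one (2,6-trans) | COc1cc([C@H]2CC(=O)C[C@H]([C@@H](O[Si](C)(C)C(C)(C)C)Cc3ccc(O[Si](C)(C)C(C)(C)C)cc3)O2)ccc1O | intermediate (not isolated)
13 | (2S,6R)-6-[(1S)-1-(TBSO)-2-[4-(TBSO)phenyl]ethyl]-2-(4-hydroxy-3-methoxyphenyl)tetrahydro-4H-pyran-4-one (2,6-cis) | COc1cc([C@@H]2CC(=O)C[C@H]([C@@H](O[Si](C)(C)C(C)(C)C)Cc3ccc(O[Si](C)(C)C(C)(C)C)cc3)O2)ccc1O | intermediate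
14 | (2S,6R)-2-(4-hydroxy-3-methoxyphenyl)-6-[(1S)-1-hydroxy-2-(4-hydroxyphenyl)ethyl]tetrahydro-4H-pyran-4-one | COc1cc([C@@H]2CC(=O)C[C@H]([C@@H](O)Cc3ccc(O)cc3)O2)ccc1O | target

**Totals**
Total steps: 6. Longest linear sequence: 5 (steps 2 to 6, from 3 and 4).

**Three steps most likely to fail**

1. Step 5 (the proposed new one-pot ring expansion and arylation). Possible failures are arylation ortho to OH or para to OMe, double arylation through the re-ionised benzylic ether, incomplete trans-to-cis equilibration, and a modest Felkin ratio. The fallback uses known chemistry only and sets out from 8, 9 and 2. The ring expansion is run alone (BF3·OEt2, CH2Cl2, −45 → 0 °C) and dihydropyranone 11 is isolated. Guaiacol 2 is brominated para to OH (NBS, MeCN, 0 °C) to 4-bromo-2-methoxyphenol F1, silylated (TBSCl, imidazole) to (4-bromo-2-methoxyphenoxy)(tert-butyl)dimethylsilane F2, and converted with Mg in THF into [4-(TBSO)-3-methoxyphenyl]magnesium bromide F3. CuBr·SMe2-catalysed 1,4-addition of F3 to 11 (THF, −78 → −40 °C, then H2O) gives, by axial attack, the (2R,6R) 2,6-trans tris-silyl ketone F4. TsOH·H2O in CH2Cl2 equilibrates F4 by retro-oxa-Michael and oxa-Michael reclosure to the (2S,6R) 2,6-cis tris-silyl ketone F5. HF·pyridine then removes all three silyl groups and the fallback comes back to the route at 14.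

2. Step 2 (copper-catalysed opening of a glycidic ester). Possible failures are Grignard addition to the ester and halohydrin formation. The fallback sets out from 5. With CuI (10 mol%) 5 opens an epoxide that carries no ester, (2S)-2-[(benzyloxy)methyl]oxirane F6, to (2S)-1-(benzyloxy)-3-[4-(TBSO)phenyl]propan-2-ol F7. Silylation (TBSCl, imidazole) gives benzyl ether (2S)-1-(benzyloxy)-2-(TBSO)-3-[4-(TBSO)phenyl]propane F8. Hydrogenolysis (H2, Pd/C, EtOAc) gives (2S)-2-(TBSO)-3-[4-(TBSO)phenyl]propan-1-ol F9. Dess–Martin oxidation comes back to the route at 8, which also bypasses steps 3 and 4.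

3. Step 4 (partial reduction). Possible failures are over-reduction to the alcohol or partial epimerisation of 8. The fallback sets out from 7. MeNH(OMe)·HCl with i-PrMgCl (THF, −20 °C) gives the Weinreb amide (2S)-2-(TBSO)-3-[4-(TBSO)phenyl]-N-methoxy-N-methylpropanamide F10. Its chelated tetrahedral intermediate with LiAlH4 (THF, −78 °C) collapses only on work-up, and the fallback comes back to the route at 8.

**Further compounds**
F1 | step 5 | 4-bromo-2-methoxyphenol | COc1cc(Br)ccc1O
F2 | step 5 | (4-bromo-2-methoxyphenoxy)(tert-butyl)dimethylsilane | COc1cc(Br)ccc1O[Si](C)(C)C(C)(C)C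
F3 | step 5 | [4-(TBSO)-3-methoxyphenyl]magnesium bromide | COc1cc([Mg]Br)ccc1O[Si](C)(C)C(C)(C)C
F4 | step 5 | (2R,6R)-2-[4-(TBSO)-3-methoxyphenyl]-6-[(1S)-1-(TBSO)-2-[4-(TBSO)phenyl]ethyl]tetrahydro-4H-pyran-4-one | COc1cc([C@H]2CC(=O)C[C@H]([C@@H](O[Si](C)(C)C(C)(C)C)Cc3ccc(O[Si](C)(C)C(C)(C)C)cc3)O2)ccc1O[Si](C)(C)C(C)(C)C
F5 | step 5 | (2S,6R)-2-[4-(TBSO)-3-methoxyphenyl]-6-[(1S)-1-(TBSO)-2-[4-(TBSO)phenyl]ethyl]tetrahydro-4H-pyran-4-one | COc1cc([C@@H]2CC(=O)C[C@H]([C@@H](O[Si](C)(C)C(C)(C)C)Cc3ccc(O[Si](C)(C)C(C)(C)C)cc3)O2)ccc1O[Si](C)(C)C(C)(C)C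
F6 | step 2 | (2S)-2-[(benzyloxy)methyl]oxirane ((S)-benzyl glycidyl ether) | c1ccccc1COC[C@@H]1CO1
F7 | step 2 | (2S)-1-(benzyloxy)-3-[4-(TBSO)phenyl]propan-2-ol | c1ccccc1COC[C@@H](O)Cc2ccc(O[Si](C)(C)C(C)(C)C)cc2
F8 | step 2 | (2S)-1-(benzyloxy)-2-(TBSO)-3-[4-(TBSO)phenyl]propane | c1ccccc1COC[C@@H](O[Si](C)(C)C(C)(C)C)Cc2ccc(O[Si](C)(C)C(C)(C)C)cc2
F9 | step 2 | (2S)-2-(TBSO)-3-[4-(TBSO)phenyl]propan-1-ol | OC[C@@H](O[Si](C)(C)C(C)(C)C)Cc1ccc(O[Si](C)(C)C(C)(C)C)cc1
F10 | step 4 | (2S)-2-(TBSO)-3-[4-(TBSO)phenyl]-N-methoxy-N-methylpropanamide | CON(C)C(=O)[C@@H](O[Si](C)(C)C(C)(C)C)Cc1ccc(O[Si](C)(C)C(C)(C)C)cc1
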